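What part of side product plus target is side product in the flask? Part of that turns on how substrate divides among three proposed exits: to intermediate B at a rate of first order in substrate, to intermediate A at a rate that also carries the partner concentration, and to self-condensation product at a rate of second order in substrate, so that of these exits partner weighs on the second.

| flask | substrate | partner | remark | time |
|---|---|---|---|---|
| winter | 13 mM | 30 mM | run made earlier |  |
| summer | 30 mM | 30 mM | run made earlier |  |
| dawn | 20 mM | 45 mM | run made earlier |  |
| flask | 20 mM | 30.0 mM |  | 10 d |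

| run | time / d | side product / % | target / % |
|---|---|---|---|
| winter | 0.833 | 0.4 | 29.5 |
| winter | 1.25 | 1.9 | 30.8 |
| winter | 2.00 | 0.2 | 34.3 |
| winter | 4.00 | 0.8 | 39.5 |
| winter | 6.00 | 1.2 | 41.7 |
| winter | 10.0 | 0.7 | 41.6 |
| summer | 0.833 | 1.8 | 30.3 |
| summer | 1.25 | 2.8 | 32.2 |
| summer | 2.00 | 2.0 | 34.9 |
| summer | 4.00 | 1.5 | 37.3 |
| summer | 6.00 | 1.8 | 36.7 |
| summer | 10.0 | 0.9 | 36.1 |
| dawn | 0.833 | 0.6 | 26.8 |
| dawn | 2.50 | 1.5 | 33.4 |
| dawn | 5.00 | 1.4 | 39.0 |
| dawn | 8.00 | 0.6 | 41.8 |
| dawn | 10.0 | 0.9 | 41.9 |

(scatter of a reading: 0.5 percentage points)

* share of side product in side product plus target at 1.0 h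
* share of side product in side product plus target at 15 h
* share of side product in side product plus target at 10 d

In each run the side product column wanders without a trend in time, so its mean can stand for a plateau: 0.867% in winter, 1.80% in summer and 1.00% at dawn. The winter and dawn runs have nearly the same charge ratio ρ of substrate to partner, 0.433 and 0.444, and their means differ by 0.13 percentage points, less than the scatter of 0.5 points on a single reading. The summer run, at twice the ρ of the dawn run, reads twice its side product, though its substrate and partner charges both differ from those of the dawn run. These runs give two levels of ρ, which do not test a proportion, so proportionality to ρ is my working assumption and not a finding, and on it the pooled coefficient g, plateau side product per unit of ρ, comes to 1.95%.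

For the flask, at ρ = 0.667, g gives 1.30%. Final target, drawn straight in ρ between the dawn and summer runs, gives 39.6%, so my share at 10 d is 3.18%. The target readings at 0.833 d average 28.9%, and with these standing in for 15 h my share is 4.32%. No run was read as early as 1.0 h, so I give no figure there.

The forecast, lower than my figures at both later times, gives 3.5%, 4% and 2.8%, saying that the side product “forms early and then stops”.

    intermediate C ⇌ intermediate D (K = 1.90, k = 3.80 h⁻¹)
    substrate + partner → intermediate A (k = 51.0 M⁻¹ h⁻¹)
    intermediate B → side product (k = 1.50 h⁻¹)
    intermediate A → target (k = 0.150 h⁻¹)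
    partner + intermediate A ⇌ intermediate C (K = 83.0 M⁻¹, k = 6.50 M⁻¹ h⁻¹)
    2 substrate → self-condensation product (k = 10.0 M⁻¹ h⁻¹)
    target ⇌ isomer of the product (K = 0.990, k = 0.800 h⁻¹)
    substrate → intermediate B (k = 0.0130 h⁻¹)
    target → over-reaction product (k = 5.00 × 10⁻⁴ h⁻¹)

The flask gives 8.20%, 3.83% and 2.77%. Its side product stands at 1.12% at 0.300 d and at 1.14% at 10.0 d, when substrate, the limiting reagent, is at 0%, while target climbs from 31.6% at 1.00 d to 40.2%. Against that 1.14%, g had offered 1.30%. In the neighbouring flask with 50 mM of substrate, ρ is 1.67, so g offers 3.25%, and that flask ends with 2.64% of side product.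

All runs were generated by integration on assumed constants; noise was put on by code.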